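**Strategy.** Ring A hides a quinone. O1 (on C8a) and the C6 hydroxyl are para, and C6 is flanked by oxygens on C5 and C7. Ring A is therefore a reduced 2,6-dimethoxy-1,4-benzoquinone, whose two CH carbons (future C4a and C8) are equivalent. The route joins this quinone to an enantiopure trans-epoxy aldehyde that carries ring B. In one photochemical operation the aldehyde C–H is exchanged for the C4–C4a bond and the quinone is reduced to a hydroquinone. The phenol O1 so created opens the strained oxirane at the benzylic carbon, giving O1–C2 and ring C with both stereocentres. Benzylation, O-methylation at C3 and one BCl3 deprotection finish the synthesis.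

Key step: step 4

Remark: flavanone numbering (O1, C2, C3, C4, C4a, C5 to C8, C8a; ring B primed) is used for all chromanones. The sense of induction in step 3 is taken from the usual face-shielding model of diarylprolinol silyl ethers.

Step 1
Reactants: 1 isovanillin (3-hydroxy-4-methoxybenzaldehyde)
Product: 2 tert-butyl 5-formyl-2-methoxyphenyl carbonate
Conditions: Boc2O, DMAP (5 mol %), CH2Cl2, 0 °C to rt
Reagents that add atoms: di-tert-butyl dicarbonate, CC(C)(C)OC(=O)OC(=O)OC(C)(C)C
Why: DMAP-catalysed O-acylation of the phenol gives an aryl tert-butyl carbonate, which has no abstractable benzylic hydrogen, makes ring B a poorer electron donor for step 4 and falls off under the Lewis acid of step 7.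

Step 2
Reactants: 2 tert-butyl 5-formyl-2-methoxyphenyl carbonate
Product: 3 tert-butyl 2-methoxy-5-[(E)-3-oxoprop-1-en-1-yl]phenyl carbonate
Conditions: Ph3P=CHCHO, toluene, 80 °C
Reagents that add atoms: (triphenylphosphoranylidene)acetaldehyde, O=CC=P(c1ccccc1)(c1ccccc1)c1ccccc1
Why: Wittig olefination with the stabilised formyl ylide should give the E-enal, and the carbonate is inert to this neutral reagent.

Step 3
Reactants: 3 tert-butyl 2-methoxy-5-[(E)-3-oxoprop-1-en-1-yl]phenyl carbonate
Product: 4 (2R,3S)-3-[3-(tert-butoxycarbonyloxy)-4-methoxyphenyl]oxirane-2-carbaldehyde (trans epoxide)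
Conditions: (R)-2-{bis[3,5-bis(trifluoromethyl)phenyl](trimethylsilyloxy)methyl}pyrrolidine (10 mol %), 35 % aq. H2O2, CH2Cl2, rt
Reagents that add atoms: hydrogen peroxide, OO
Why: In this iminium–enamine organocatalytic epoxidation (Weitz–Scheffer type), hydrogen peroxide adds to the beta carbon of the E-iminium ion on the face left open by the diaryl(silyloxy)methyl group and the enamine then closes the oxirane, so the catalyst sets both C2 (R) and C3 (S) of the trans epoxide.

Step 4
Reactants: 4 (2R,3S)-3-[3-(tert-butoxycarbonyloxy)-4-methoxyphenyl]oxirane-2-carbaldehyde; 5 2,6-dimethoxy-1,4-benzoquinone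
Product: 7 (2R,3R)-2-[3-(tert-butoxycarbonyloxy)-4-methoxyphenyl]-3,6-dihydroxy-5,7-dimethoxychroman-4-one, via acylhydroquinone epoxy ketone 6 (not isolated)
Conditions: hν (405 nm LEDs), PhCF3, degassed, 15 °C; then pyridinium p-toluenesulfonate (10 mol %), rt, same flask
Reagents that add atoms: none
Why: Proposed new method: light above 400 nm excites only quinone 5, whose triplet abstracts the formyl hydrogen of 4; the acyl radical bonds to C3 of the quinone (the future C4a, giving the C4–C4a bond), and tautomerisation to the aromatic acylhydroquinone 6 turns the neighbouring quinone carbonyl oxygen into the phenol O1, which opens the strained oxirane at its benzylic carbon (giving the O1–C2 bond), the acid catalyst only completing this closure. The closest known reaction types are the photo-Friedel–Crafts acylation of 1,4-quinones with aldehydes and the cyclisation of 2'-hydroxychalcone epoxides to trans-3-hydroxyflavanones (the ring-forming event of the Algar–Flynn–Oyamada manifold), but their tandem use, an alpha,beta-epoxy aldehyde as acyl donor and a 2,6-dialkoxyquinone as acceptor are untested. Ring C closes in the 6-endo-tet mode on the epoxide, preferred over 5-exo attack at the alpha carbon because the para-methoxy group of ring B carries the developing positive charge at C2 while the ring strain is released. C3 keeps the R configuration of the oxirane carbon of 4 because its C–O bond is never broken, and C2 becomes R by backside attack on the S benzylic carbon; if the opening drifts towards an open cation, the C3 substituent still directs closure to the 2,3-trans diequatorial product, so the same isomer should result. Site selectivity needs no control element, because C3 and C5 are the only CH carbons of 5 and are related by its mirror plane, and the 5-methoxy, 6-hydroxy, 7-methoxy pattern of ring A follows directly. Chemoselectivity for the formyl C–H is secured by the absence of benzyl ether C–H bonds, by the carbonate that weakens ring B as an electron donor towards the excited quinone, and by the sigma character of the acyl radical, for which loss of CO to an oxiranyl radical and beta-scission to a ketene are both uphill.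

Step 5
Reactants: 7 (2R,3R)-2-[3-(tert-butoxycarbonyloxy)-4-methoxyphenyl]-3,6-dihydroxy-5,7-dimethoxychroman-4-one
Product: 8 (2R,3R)-6-(benzyloxy)-2-[3-(tert-butoxycarbonyloxy)-4-methoxyphenyl]-3-hydroxy-5,7-dimethoxychroman-4-one
Conditions: BnBr, K2CO3, Bu4NI (cat.), acetone, rt, argon
Reagents that add atoms: benzyl bromide, BrCc1ccccc1
Why: In this Williamson ether synthesis only the phenolic 6-OH is acidic enough for K2CO3, so the secondary 3-OH stays free and the mild base at room temperature should leave C2 and C3 untouched.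

Step 6
Reactants: 8 (2R,3R)-6-(benzyloxy)-2-[3-(tert-butoxycarbonyloxy)-4-methoxyphenyl]-3-hydroxy-5,7-dimethoxychroman-4-one
Product: 9 (2R,3R)-6-(benzyloxy)-2-[3-(tert-butoxycarbonyloxy)-4-methoxyphenyl]-3,5,7-trimethoxychroman-4-one
Conditions: MeOTf, 2,6-di-tert-butyl-4-methylpyridine, CH2Cl2, 0 °C to rt
Reagents that add atoms: methyl trifluoromethanesulfonate, COS(=O)(=O)C(F)(F)F
Why: SN2 O-alkylation of the neutral alcohol by methyl triflate with a hindered, non-nucleophilic pyridine as acid trap forms no enolate or alkoxide, so ring opening, oxidation to the flavonol and epimerisation at C2 or C3 are avoided.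

Step 7
Reactants: 9 (2R,3R)-6-(benzyloxy)-2-[3-(tert-butoxycarbonyloxy)-4-methoxyphenyl]-3,5,7-trimethoxychroman-4-one
Product: 10 (2R,3R)-5,6-dihydroxy-2-(3-hydroxy-4-methoxyphenyl)-3,7-dimethoxychroman-4-one (target)
Conditions: BCl3, pentamethylbenzene, CH2Cl2, −78 to 0 °C, argon; then aqueous work-up at pH 4 to 5
Reagents that add atoms: none
Why: In this chelation-controlled Lewis-acid ether cleavage, BCl3 held in a six-membered chelate between the C4 carbonyl and the peri 5-methoxy group removes that methyl selectively and also cleaves the crowded 6-benzyl ether (cation trapped by pentamethylbenzene in a Friedel–Crafts alkylation) and the tert-butyl carbonate, while the 7-, 4'- and aliphatic 3-methyl ethers lack such activation at low temperature.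

Compound list
1 | isovanillin (3-hydroxy-4-methoxybenzaldehyde) | COc1ccc(C=O)cc1O | starting material
2 | tert-butyl 5-formyl-2-methoxyphenyl carbonate | COc1ccc(C=O)cc1OC(=O)OC(C)(C)C | intermediate
3 | tert-butyl 2-methoxy-5-[(E)-3-oxoprop-1-en-1-yl]phenyl carbonate | COc1ccc(/C=C/C=O)cc1OC(=O)OC(C)(C)C | intermediate
4 | (2R,3S)-3-[3-(tert-butoxycarbonyloxy)-4-methoxyphenyl]oxirane-2-carbaldehyde | O=C[C@@H]1O[C@H]1c2ccc(OC)c(OC(=O)OC(C)(C)C)c2 | intermediate
5 | 2,6-dimethoxy-1,4-benzoquinone | COC1=CC(=O)C=C(OC)C1=O | starting material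
6 | (3,6-dihydroxy-2,4-dimethoxyphenyl) {(2R,3S)-3-[3-(tert-butoxycarbonyloxy)-4-methoxyphenyl]oxiran-2-yl} ketone | COc1cc(O)c(C(=O)[C@@H]2O[C@H]2c3ccc(OC)c(OC(=O)OC(C)(C)C)c3)c(OC)c1O | intermediate
7 | (2R,3R)-2-[3-(tert-butoxycarbonyloxy)-4-methoxyphenyl]-3,6-dihydroxy-5,7-dimethoxychroman-4-one | COc1ccc([C@H]2Oc3cc(OC)c(O)c(OC)c3C(=O)[C@@H]2O)cc1OC(=O)OC(C)(C)C | intermediate
8 | (2R,3R)-6-(benzyloxy)-2-[3-(tert-butoxycarbonyloxy)-4-methoxyphenyl]-3-hydroxy-5,7-dimethoxychroman-4-one | COc1ccc([C@H]2Oc3cc(OC)c(OCc4ccccc4)c(OC)c3C(=O)[C@@H]2O)cc1OC(=O)OC(C)(C)C | intermediate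
9 | (2R,3R)-6-(benzyloxy)-2-[3-(tert-butoxycarbonyloxy)-4-methoxyphenyl]-3,5,7-trimethoxychroman-4-one | COc1ccc([C@H]2Oc3cc(OC)c(OCc4ccccc4)c(OC)c3C(=O)[C@@H]2OC)cc1OC(=O)OC(C)(C)C | intermediate
10 | (2R,3R)-5,6-dihydroxy-2-(3-hydroxy-4-methoxyphenyl)-3,7-dimethoxychroman-4-one | COc1ccc([C@H]2Oc3cc(OC)c(O)c(O)c3C(=O)[C@@H]2OC)cc1O | target

Total step count: 7. Longest linear sequence: 7 steps (1 to 10); quinone 5 enters as purchased.

Steps most likely to fail

Step 4 (bears the label).
- What may go wrong: hydrogen abstraction by the donor-substituted quinone triplet may be too slow. Ring B may quench the excited state by electron transfer. The radical pair may collapse at oxygen instead of carbon. The acyl radical may fragment. The epoxy ketone may undergo a 1,2-acyl shift or attack at its alpha carbon before O1 reaches C2.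
- Fallback: this uses known chemistry and still makes both bonds in one operation, but from a tethered singlet radical pair. It sets out from 4 and 5. Pinnick oxidation of 4 (NaClO2, NaH2PO4, 2-methyl-2-butene, t-BuOH/H2O, 0 °C) would give (2R,3S)-3-[3-(tert-butoxycarbonyloxy)-4-methoxyphenyl]oxirane-2-carboxylic acid F1, to be used cold and at once. Reduction of 5 with Na2S2O4 would give 2,6-dimethoxybenzene-1,4-diol F2. Steglich esterification (1-ethyl-3-(3-dimethylaminopropyl)carbodiimide, DMAP, CH2Cl2, 0 °C) at the unhindered hydroxyl of F2 would give 4-hydroxy-3,5-dimethoxyphenyl (2R,3S)-3-[3-(tert-butoxycarbonyloxy)-4-methoxyphenyl]oxirane-2-carboxylate F3. Photo-Fries rearrangement of F3 (300 nm, MeCN) can deliver the acyl group only to the two equivalent ortho carbons, because the para carbon carries the hydroxyl. This gives 6, and the same epoxide opening brings the route back at 7.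

Step 7.
- What may go wrong: the aliphatic 3-O-methyl group may be lost through a five-membered chelate with the C4 carbonyl. Further demethylation may occur next to the freshly bared phenols. The Lewis acid may open the O1–C2 bond and erode the C2 configuration.
- Fallback: the order is changed so that no Lewis acid meets the 3-methyl ether and the last step is a neutral hydrogenolysis. It sets out from 7. BCl3 (CH2Cl2, −78 to 0 °C) would remove the 5-methyl group and the carbonate to give (2R,3R)-3,5,6-trihydroxy-2-(3-hydroxy-4-methoxyphenyl)-7-methoxychroman-4-one F4. BnBr and K2CO3 in acetone would alkylate the 6- and 3'-hydroxyls while the chelated 5-hydroxyl stays free, giving (2R,3R)-6-(benzyloxy)-2-[3-(benzyloxy)-4-methoxyphenyl]-3,5-dihydroxy-7-methoxychroman-4-one F5. MeOTf with 2,6-di-tert-butyl-4-methylpyridine would methylate the 3-hydroxyl to give (2R,3R)-6-(benzyloxy)-2-[3-(benzyloxy)-4-methoxyphenyl]-5-hydroxy-3,7-dimethoxychroman-4-one F6. Hydrogenolysis (H2, Pd/C, EtOAc) comes back to the route at 10.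

Step 3.
- What may go wrong: the electron-rich aryl oxirane may open solvolytically or rearrange in aqueous peroxide or on silica. Facial selectivity may be insufficient. The carbonate may be slowly transferred to the amine catalyst.
- Fallback: reagent control on the allylic alcohol replaces iminium catalysis. It sets out from 3. Luche reduction (NaBH4, CeCl3·7H2O, MeOH, 0 °C) would give tert-butyl 5-[(E)-3-hydroxyprop-1-en-1-yl]-2-methoxyphenyl carbonate F7. Sharpless asymmetric epoxidation (Ti(OiPr)4, L-(+)-diethyl tartrate, t-BuOOH, 4 Å molecular sieves, CH2Cl2, −20 °C) would give tert-butyl 5-[(2S,3S)-3-(hydroxymethyl)oxiran-2-yl]-2-methoxyphenyl carbonate F8. Parikh–Doering oxidation (SO3·pyridine, DMSO, Et3N) comes back to the route at 4.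

Further compounds
F1 | step 4 | (2R,3S)-3-[3-(tert-butoxycarbonyloxy)-4-methoxyphenyl]oxirane-2-carboxylic acid | OC(=O)[C@@H]1O[C@H]1c2ccc(OC)c(OC(=O)OC(C)(C)C)c2
F2 | step 4 | 2,6-dimethoxybenzene-1,4-diol | COc1cc(O)cc(OC)c1O
F3 | step 4 | 4-hydroxy-3,5-dimethoxyphenyl (2R,3S)-3-[3-(tert-butoxycarbonyloxy)-4-methoxyphenyl]oxirane-2-carboxylate | COc1cc(OC(=O)[C@@H]2O[C@H]2c3ccc(OC)c(OC(=O)OC(C)(C)C)c3)cc(OC)c1O
F4 | step 7 | (2R,3R)-3,5,6-trihydroxy-2-(3-hydroxy-4-methoxyphenyl)-7-methoxychroman-4-one | COc1ccc([C@H]2Oc3cc(OC)c(O)c(O)c3C(=O)[C@@H]2O)cc1O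
F5 | step 7 | (2R,3R)-6-(benzyloxy)-2-[3-(benzyloxy)-4-methoxyphenyl]-3,5-dihydroxy-7-methoxychroman-4-one | COc1ccc([C@H]2Oc3cc(OC)c(OCc4ccccc4)c(O)c3C(=O)[C@@H]2O)cc1OCc5ccccc5
F6 | step 7 | (2R,3R)-6-(benzyloxy)-2-[3-(benzyloxy)-4-methoxyphenyl]-5-hydroxy-3,7-dimethoxychroman-4-one | COc1ccc([C@H]2Oc3cc(OC)c(OCc4ccccc4)c(O)c3C(=O)[C@@H]2OC)cc1OCc5ccccc5
F7 | step 3 | tert-butyl 5-[(E)-3-hydroxyprop-1-en-1-yl]-2-methoxyphenyl carbonate | COc1ccc(/C=C/CO)cc1OC(=O)OC(C)(C)C
F8 | step 3 | tert-butyl 5-[(2S,3S)-3-(hydroxymethyl)oxiran-2-yl]-2-methoxyphenyl carbonate | OC[C@@H]1O[C@H]1c2ccc(OC)c(OC(=O)OC(C)(C)C)c2
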